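## Retrosynthetic overview

1. Enabling feature: in the nine-membered carbocycle the tertiary carbinol C7 (OH, CH3) sits next to the C8–C9 oxirane, with the oxirane oxygen syn to the C7 hydroxyl. This syn-2,3-epoxy alcohol is the retron of a hydroxyl-directed epoxidation of a (Z)-cyclononenol, which is the adduct of a C8 (Z)-alkenyl metal and a C7 methyl ketone; the C7–C8 bond therefore closes the carbocycle.
2. The bicyclic acetal is opened at O2–C1 to a lactol and a C1 mesylate, and the lactol is traced back to a butenolide (C3 carbonyl = masked acetal carbon), which is inert during ring closure and epoxidation.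
3. The monocyclic ring-closure precursor comes from an Ireland–Claisen acid: the C4a–C11a bond, both stereocentres and the C4=C12 geometry arise by chirality transfer from a C12 carbinol.
4. Fragments: a C12–C17 aldehyde from D-erythronolactone acetonide and MeMgBr; a C3–C7/C18 ynoate from hex-5-yn-2-one; a C1/C8–C11a/C19 acid from 3-chloro-2-(chloromethyl)propene, ethynyltrimethylsilane and CO2.
5. Ring order: butenolide (step 19), nine-membered carbocycle (step 21), oxirane (step 22), pyran of the bicyclic acetal (step 24).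

Key step: step 21

Remark: xenicane locants are used throughout (C1 = OCH2, O2, C3 = acetal CH, C4, C4a, C5–C11, C11a, C12 = ring =CH, C13 = OCH, C14 = CHOH, C15 = CMe2OH, C18 = CH3 on C7, C19 = exocyclic CH2 on C11); the target is then (3S,4aS,7S,8R,9R,11aR,13R,14R).

## Route

Step 1
Reactants: 1 2,3-O-isopropylidene-D-erythronolactone
Product: 2 2-[(4R,5R)-5-(hydroxymethyl)-2,2-dimethyl-1,3-dioxolan-4-yl]propan-2-ol
Conditions: MeMgBr (3 equiv), THF, 0 °C to rt; aq. NH4Cl
Reagents that add atoms: methylmagnesium bromide, C[Mg]Br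
Why: Double Grignard addition to the lactone carbonyl builds the C15 dimethylcarbinol and frees the primary alcohol, while C13 and C14 come unchanged from the chiral pool.

Step 2
Reactants: 2 dioxolane diol
Product: 3 (4R,5R)-bis(triethylsilyl) ether of 2
Conditions: Et3SiOTf (2.4 equiv), 2,6-lutidine, CH2Cl2, −78 to 0 °C
Reagents that add atoms: triethylsilyl trifluoromethanesulfonate, CC[Si](CC)(CC)OS(=O)(=O)C(F)(F)F
Why: Silylation with a silyl triflate protects the primary and the hindered tertiary alcohol alike.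

Step 3
Reactants: 3 bis(triethylsilyl) ether
Product: 4 (4S,5R)-2,2-dimethyl-5-{2-[(triethylsilyl)oxy]propan-2-yl}-1,3-dioxolane-4-carbaldehyde
Conditions: (COCl)2, DMSO, CH2Cl2, −78 to −40 °C; Et3N, −78 °C
Reagents that add atoms: none
Why: Swern oxidation applied directly to a primary triethylsilyl ether cleaves only the primary Si–O bond and delivers the aldehyde, the tertiary silyl ether and the cis-dioxolane stereocentres staying intact at low temperature.

Step 4
Reactants: 5 hex-5-yn-2-one
Product: 6 2-(but-3-yn-1-yl)-2-methyl-1,3-dioxolane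
Conditions: HOCH2CH2OH, TsOH (cat.), benzene, reflux, Dean–Stark
Reagents that add atoms: ethylene glycol, OCCO
Why: Acid-catalysed ketalisation with azeotropic removal of water masks the future C7 ketone against the organometallic and hydride steps.

Step 5
Reactants: 6 dioxolane alkyne
Product: 8 methyl 5-(2-methyl-1,3-dioxolan-2-yl)pent-2-ynoate, via lithium acetylide 7 (not isolated)
Conditions: n-BuLi, THF, −78 °C; ClCO2Me, −78 to 0 °C
Reagents that add atoms: methyl chloroformate, COC(Cl)=O
Why: C-Acylation of a lithium acetylide with a chloroformate gives the ynoate that carries C3.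

Step 6
Reactants: 8 ynoate; 4 aldehyde
Product: 10 methyl (2Z)-2-[(R)-hydroxy(dioxolanyl)methyl]-5-(2-methyl-1,3-dioxolan-2-yl)pent-2-enoate (12R), via alkenylalane 9 (not isolated)
Conditions: i-Bu2AlH, HMPA, THF, 0 °C; then 4, 0 °C to rt; aq. tartrate work-up
Reagents that add atoms: none
Why: Conjugate hydroalumination (syn addition of H and Al) gives the α-alumino enoate 9 with the chain cis to the ester, and its aldol-type addition to 4 (vinylalumination) under non-chelating conditions should follow the Felkin–Anh model, setting C12 as R (anti to the C13 oxygen).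

Step 7
Reactants: 10 hydroxy enoate
Product: 11 (1R,2E)-2-(hydroxymethyl)pent-2-en-1-ol diol (C3 and C12 hydroxyls)
Conditions: i-Bu2AlH (3 equiv), CH2Cl2, −78 °C
Reagents that add atoms: none
Why: 1,2-Reduction of the enoate ester by i-Bu2AlH gives the primary allylic alcohol without touching the trisubstituted alkene, ketal or acetonide.

Step 8
Reactants: 11 diol
Product: 12 (1R,2E)-allylic alcohol with primary triethylsilyl ether at C3
Conditions: Et3SiCl (1.05 equiv), imidazole, CH2Cl2, −20 °C
Reagents that add atoms: chlorotriethylsilane, CC[Si](Cl)(CC)CC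
Why: Selective silylation of the unhindered primary allylic alcohol leaves the hindered secondary C12 carbinol free for esterification.

Step 9
Reactants: 13 3-chloro-2-(chloromethyl)prop-1-ene (3 equiv); 14 ethynyl(trimethyl)silane
Product: 15 (5-chloro-4-methylidenepent-1-yn-1-yl)(trimethyl)silane
Conditions: CuI (10 mol%), NaI (10 mol%), K2CO3, DMF, rt
Reagents that add atoms: none
Why: Copper-catalysed allyl–alkynyl coupling joins C9 to C10; excess dichloride keeps substitution to one allylic chloride.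

Step 10
Reactants: 15 allylic chloride
Product: 17 3-methylidene-6-(trimethylsilyl)hex-5-ynoic acid, via allylic Grignard reagent 16 (not isolated)
Conditions: Mg, THF, 0 °C (slow addition); CO2, −78 °C to rt; cold 1 M HCl
Reagents that add atoms: carbon dioxide, O=C=O
Why: Carboxylation of an allylic Grignard reagent installs C1; both allyl termini are CH2 groups, so either mode of attack gives the same β,γ-unsaturated acid.

Step 11
Reactants: 12 allylic alcohol; 17 acid
Product: 18 (1R,2E)-allylic 3-methylidene-6-(trimethylsilyl)hex-5-ynoate ester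
Conditions: DCC, DMAP (cat.), CH2Cl2, 0 °C to rt
Reagents that add atoms: none
Why: Steglich esterification acylates the secondary C12 alcohol under mild conditions that keep the β,γ-unsaturated acyl group unconjugated.

Step 12
Reactants: 18 allylic ester
Product: 22 Claisen acid (2R,3S,4Z)-pent-4-enoic acid (C1 acid; 4aS,11aR), via lithium dienolate 19 (not isolated), via silyl ketene acetal 20 (not isolated), via trimethylsilyl ester 21 (not isolated)
Conditions: LiN(i-Pr)2, THF/HMPA 4:1, −78 °C; Me3SiCl; −78 to 40 °C; pH 5 aqueous work-up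
Reagents that add atoms: none
Why: Ireland–Claisen rearrangement: enolisation in the presence of HMPA gives the Z(O)-enolate 19, and its ketene acetal 20 rearranges through a chair with the C13 dioxolanyl group equatorial, so that chirality transfer from C12 sets C4a (S) and C11a (R) and places C13 cis to C3 on the new C4=C12 bond.

Step 13
Reactants: 22 Claisen acid
Product: 23 (2R,3S,4Z)-pent-4-en-1-ol (C1 alcohol)
Conditions: LiAlH4, Et2O, 0 °C
Reagents that add atoms: none
Why: Hydride reduction of the carboxylic acid gives the C1 primary alcohol; silyl ethers, ketals and the silylalkyne are inert to LiAlH4 at 0 °C.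

Step 14
Reactants: 23 alcohol
Product: 24 C1 methanesulfonate
Conditions: MeSO2Cl, Et3N, CH2Cl2, −20 °C
Reagents that add atoms: methanesulfonyl chloride, CS(Cl)(=O)=O
Why: Sulfonate ester formation installs at C1 the leaving group needed for the last ring closure and blocks the hydroxyl in all steps between.

Step 15
Reactants: 24 alkynylsilane
Product: 25 1-iodoalkyne
Conditions: N-iodosuccinimide, AgNO3 (10 mol%), DMF, rt, dark
Reagents that add atoms: N-iodosuccinimide, O=C1CCC(=O)N1I
Why: Silver-catalysed iododesilylation converts the alkynylsilane directly into the iodoalkyne without attacking the alkenes.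

Step 16
Reactants: 25 iodoalkyne
Product: 26 (Z)-iodoalkene (C8=C9)
Conditions: 2-nitrobenzenesulfonylhydrazide, Et3N, THF/i-PrOH, rt
Reagents that add atoms: none
Why: Diimide reduction adds H2 cis to the iodoalkyne, giving the (Z)-iodoalkene, and is much faster there than at the 1,1-disubstituted and trisubstituted alkenes.

Step 17
Reactants: 26 (Z)-iodoalkene
Product: 27 (Z)-enal (C3 aldehyde)
Conditions: (COCl)2, DMSO, CH2Cl2, −78 to −40 °C; Et3N
Reagents that add atoms: none
Why: Swern oxidation applied directly to the primary allylic triethylsilyl ether gives the enal while the tertiary silyl ether, mesylate and iodoalkene are untouched.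

Step 18
Reactants: 27 enal
Product: 28 (Z)-enoic acid (C3 acid)
Conditions: NaClO2, NaH2PO4, 2-methylbut-2-ene, t-BuOH/H2O, 0 °C; used at once
Reagents that add atoms: sodium chlorite, [Na+].[O-]Cl=O
Why: Pinnick oxidation takes the enal to the acid without isomerising the alkene; the weakly acidic buffer keeps the carboxylate from displacing the mesylate.

Step 19
Reactants: 28 enoic acid
Product: 30 butenolide 14,15-diol with C7 methyl ketone, via seco hydroxy acid 29 (not isolated)
Conditions: 2 M HCl, THF, rt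
Reagents that add atoms: water, O
Why: Acid hydrolysis removes acetonide, dioxolane and silyl ether, and the liberated (Z)-4-hydroxy-2-enoic acid 29 lactonises to the five-membered butenolide, the usual outcome for γ,δ-dihydroxy (Z)-enoic acids.

Step 20
Reactants: 30 butenolide diol
Product: 31 butenolide with 14-O-triethylsilyl ether
Conditions: Et3SiCl, imidazole, DMAP (cat.), CH2Cl2, 0 °C to rt
Reagents that add atoms: chlorotriethylsilane, CC[Si](Cl)(CC)CC
Why: Silylation of the secondary C14 hydroxyl (the tertiary C15 hydroxyl does not react) prevents O14 from acting as an alternative lactol oxygen in steps 23 and 24.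

Step 21
Reactants: 31 keto (Z)-iodoalkene butenolide
Product: 33 (Z)-cyclononenol (4aS,7S,11aR,13R,14R), via alkenylchromium dichloride 32 (not isolated)
Conditions: CrCl2 (8 equiv), NiCl2 (2 mol%), DMSO, rt to 40 °C, 3 mM
Reagents that add atoms: none
Why: CrCl2 reduces NiCl2 to zerovalent nickel, which inserts into the C8–I bond with retention of the (Z)-geometry; transmetalation to trivalent chromium gives 32, which adds to the C7 ketone through a chromium-bridged four-centre transition state (Nozaki–Hiyama–Kishi reaction; closest precedent: alkenyl halide–carbonyl NHK closures of medium rings and NHK cyclisations onto ketones). The nine-membered carbocycle closes in the 9-exo-trig mode, C8 attacking the carbonyl carbon while the C=O bond stays outside the ring. The C7 stereocentre is substrate-controlled: with the butenolide on C4a and the CH2OMs arm on C11a pseudo-equatorial, the C5–C6–C7 chain is expected to fold so that the chromium-bound oxygen lies on the face of H-4a and the C18 methyl points to the periphery, presenting the Re face of the ketone to C8 (7S); this preference is a conformational expectation and is not secured. The step needs chemoselectivity, which the non-basic organochromium reagent provides (no reaction with butenolide, mesylate or silyl ether, no enolisation of the methyl ketone), and high dilution against dimerisation. The (Z)-allylic tertiary alcohol formed is the handle that steers the epoxidation of step 22.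

Step 22
Reactants: 33 (Z)-cyclononenol
Product: 34 syn-epoxy alcohol (7S,8R,9R)
Conditions: VO(acac)2 (5 mol%), t-BuOOH, CH2Cl2, 0 °C
Reagents that add atoms: tert-butyl hydroperoxide, CC(C)(C)OO
Why: Vanadium-catalysed hydroxyl-directed epoxidation delivers oxygen to the C8=C9 face syn to the coordinating C7 hydroxyl, as is general for medium-ring (Z)-allylic alcohols, setting C8 and C9; the electron-poor butenolide alkene and the undirected exocyclic methylene do not react.

Step 23
Reactants: 34 epoxy butenolide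
Product: 35 lactol (C3 hemiacetal, anomer mixture)
Conditions: i-Bu2AlH (3.5 equiv), CH2Cl2, −78 °C; aq. tartrate work-up
Reagents that add atoms: none
Why: Lactone-to-lactol reduction by i-Bu2AlH at −78 °C brings C3 to the acetal oxidation level; epoxide and primary mesylate are inert at this temperature.

Step 24
Reactants: 35 lactol mesylate
Product: 36 14-O-triethylsilyl ether of the target
Conditions: Cs2CO3, MeCN, 40 °C
Reagents that add atoms: none
Why: Intramolecular Williamson etherification (anomeric O-alkylation, 6-exo-tet) of the deprotonated hemiacetal on the C1 mesylate closes the pyran; the anomers equilibrate and only the one that places O13 equatorial on the trans-fused chair can close, which sets C3 as S.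

Step 25
Reactants: 36 silyl ether
Product: 37 target CNP0281409.2
Conditions: Bu4NF, THF, 0 °C
Reagents that add atoms: none
Why: Fluoride-mediated desilylation frees the C14 hydroxyl under non-acidic conditions, which the acid-labile dihydrofuran acetal and the epoxy alcohol tolerate.

## Compound list

1 | 2,3-O-isopropylidene-D-erythronolactone, (3aR,6aR)-2,2-dimethyldihydrofuro[3,4-d][1,3]dioxol-4(3aH)-one | O=C1OC[C@H]2OC(C)(C)O[C@@H]12 | starting material
2 | 2-[(4R,5R)-5-(hydroxymethyl)-2,2-dimethyl-1,3-dioxolan-4-yl]propan-2-ol | OC[C@H]1OC(C)(C)O[C@H]1C(C)(C)O | intermediate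
3 | (4R,5R)-2,2-dimethyl-4-{2-[(triethylsilyl)oxy]propan-2-yl}-5-{[(triethylsilyl)oxy]methyl}-1,3-dioxolane | CC[Si](CC)(CC)OC[C@H]1OC(C)(C)O[C@H]1C(C)(C)O[Si](CC)(CC)CC | intermediate
4 | (4S,5R)-2,2-dimethyl-5-{2-[(triethylsilyl)oxy]propan-2-yl}-1,3-dioxolane-4-carbaldehyde | O=C[C@H]1OC(C)(C)O[C@H]1C(C)(C)O[Si](CC)(CC)CC | intermediate
5 | hex-5-yn-2-one | CC(=O)CCC#C | starting material
6 | 2-(but-3-yn-1-yl)-2-methyl-1,3-dioxolane | CC1(CCC#C)OCCO1 | intermediate
7 | [4-(2-methyl-1,3-dioxolan-2-yl)but-1-yn-1-yl]lithium | [Li]C#CCCC1(C)OCCO1 | intermediate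
8 | methyl 5-(2-methyl-1,3-dioxolan-2-yl)pent-2-ynoate | COC(=O)C#CCCC1(C)OCCO1 | intermediate
9 | methyl (2E)-2-[bis(2-methylpropyl)alumanyl]-5-(2-methyl-1,3-dioxolan-2-yl)pent-2-enoate (H and Al cis, chain cis to ester) | COC(=O)/C(=C\CCC1(C)OCCO1)[Al](CC(C)C)CC(C)C | intermediate
10 | methyl (2Z)-2-[(R)-{(4R,5R)-2,2-dimethyl-5-[2-(triethylsilyloxy)propan-2-yl]-1,3-dioxolan-4-yl}(hydroxy)methyl]-5-(2-methyl-1,3-dioxolan-2-yl)pent-2-enoate | COC(=O)/C(=C\CCC1(C)OCCO1)[C@@H](O)[C@H]2OC(C)(C)O[C@H]2C(C)(C)O[Si](CC)(CC)CC | intermediate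
11 | (1R,2E)-1-{(4R,5R)-2,2-dimethyl-5-[2-(triethylsilyloxy)propan-2-yl]-1,3-dioxolan-4-yl}-2-(hydroxymethyl)-5-(2-methyl-1,3-dioxolan-2-yl)pent-2-en-1-ol | OC/C(=C\CCC1(C)OCCO1)[C@@H](O)[C@H]2OC(C)(C)O[C@H]2C(C)(C)O[Si](CC)(CC)CC | intermediate
12 | (1R,2E)-1-{(4R,5R)-2,2-dimethyl-5-[2-(triethylsilyloxy)propan-2-yl]-1,3-dioxolan-4-yl}-5-(2-methyl-1,3-dioxolan-2-yl)-2-{[(triethylsilyl)oxy]methyl}pent-2-en-1-ol | CC[Si](CC)(CC)OC/C(=C\CCC1(C)OCCO1)[C@@H](O)[C@H]2OC(C)(C)O[C@H]2C(C)(C)O[Si](CC)(CC)CC | intermediate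
13 | 3-chloro-2-(chloromethyl)prop-1-ene | C=C(CCl)CCl | starting material
14 | ethynyl(trimethyl)silane | C#C[Si](C)(C)C | starting material
15 | (5-chloro-4-methylidenepent-1-yn-1-yl)(trimethyl)silane | C=C(CCl)CC#C[Si](C)(C)C | intermediate
16 | chloro[2-methylidene-5-(trimethylsilyl)pent-4-yn-1-yl]magnesium | C=C(C[Mg]Cl)CC#C[Si](C)(C)C | intermediate
17 | 3-methylidene-6-(trimethylsilyl)hex-5-ynoic acid | OC(=O)CC(=C)CC#C[Si](C)(C)C | intermediate
18 | 3-methylidene-6-(trimethylsilyl)hex-5-ynoate ester of alcohol 12 (12R; C3 silyloxymethyl cis to the C5 chain) | C=C(CC#C[Si](C)(C)C)CC(=O)O[C@H](/C(CO[Si](CC)(CC)CC)=C/CCC1(C)OCCO1)[C@H]2OC(C)(C)O[C@H]2C(C)(C)O[Si](CC)(CC)CC | intermediate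
19 | lithium Z(O)-dienolate of 18 (OLi cis to the alkenyl substituent on C11a) | C=C(CC#C[Si](C)(C)C)/C=C(\O[Li])O[C@H](/C(CO[Si](CC)(CC)CC)=C/CCC1(C)OCCO1)[C@H]2OC(C)(C)O[C@H]2C(C)(C)O[Si](CC)(CC)CC | intermediate
20 | trimethylsilyl ketene acetal of 18, same geometry as 19 | C=C(CC#C[Si](C)(C)C)/C=C(\O[Si](C)(C)C)O[C@H](/C(CO[Si](CC)(CC)CC)=C/CCC1(C)OCCO1)[C@H]2OC(C)(C)O[C@H]2C(C)(C)O[Si](CC)(CC)CC | intermediate
21 | trimethylsilyl ester of acid 22 | C[Si](C)(C)OC(=O)[C@@H](C(=C)CC#C[Si](C)(C)C)[C@H](CCC1(C)OCCO1)/C(CO[Si](CC)(CC)CC)=C/[C@H]2OC(C)(C)O[C@H]2C(C)(C)O[Si](CC)(CC)CC | intermediate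
22 | (2R,3S,4Z)-5-{(4R,5R)-2,2-dimethyl-5-[2-(triethylsilyloxy)propan-2-yl]-1,3-dioxolan-4-yl}-3-[2-(2-methyl-1,3-dioxolan-2-yl)ethyl]-2-[5-(trimethylsilyl)pent-1-en-4-yn-2-yl]-4-{[(triethylsilyl)oxy]methyl}pent-4-enoic acid | OC(=O)[C@@H](C(=C)CC#C[Si](C)(C)C)[C@H](CCC1(C)OCCO1)/C(CO[Si](CC)(CC)CC)=C/[C@H]2OC(C)(C)O[C@H]2C(C)(C)O[Si](CC)(CC)CC | intermediate
23 | (2R,3S,4Z)-pent-4-en-1-ol corresponding to 22 (C1 = CH2OH) | OC[C@@H](C(=C)CC#C[Si](C)(C)C)[C@H](CCC1(C)OCCO1)/C(CO[Si](CC)(CC)CC)=C/[C@H]2OC(C)(C)O[C@H]2C(C)(C)O[Si](CC)(CC)CC | intermediate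
24 | methanesulfonate of 23 (C1–OMs) | CS(=O)(=O)OC[C@@H](C(=C)CC#C[Si](C)(C)C)[C@H](CCC1(C)OCCO1)/C(CO[Si](CC)(CC)CC)=C/[C@H]2OC(C)(C)O[C@H]2C(C)(C)O[Si](CC)(CC)CC | intermediate
25 | 1-iodoalkyne: 24 with C8 iodide in place of the trimethylsilyl group | CS(=O)(=O)OC[C@@H](C(=C)CC#CI)[C@H](CCC1(C)OCCO1)/C(CO[Si](CC)(CC)CC)=C/[C@H]2OC(C)(C)O[C@H]2C(C)(C)O[Si](CC)(CC)CC | intermediate
26 | (Z)-iodoalkene: 25 with (8Z)-C8H(I)=C9H (4aS,11aR,13R,14R) | CS(=O)(=O)OC[C@@H](C(=C)C/C=C\I)[C@H](CCC1(C)OCCO1)/C(CO[Si](CC)(CC)CC)=C/[C@H]2OC(C)(C)O[C@H]2C(C)(C)O[Si](CC)(CC)CC | intermediate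
27 | (Z)-enal: 26 with C3 as CHO, cis to C13 | CS(=O)(=O)OC[C@@H](C(=C)C/C=C\I)[C@H](CCC1(C)OCCO1)/C(C=O)=C/[C@H]2OC(C)(C)O[C@H]2C(C)(C)O[Si](CC)(CC)CC | intermediate
28 | (Z)-enoic acid: 26 with C3 as CO2H, cis to C13 | CS(=O)(=O)OC[C@@H](C(=C)C/C=C\I)[C@H](CCC1(C)OCCO1)/C(C(O)=O)=C/[C@H]2OC(C)(C)O[C@H]2C(C)(C)O[Si](CC)(CC)CC | intermediate
29 | seco hydroxy acid: 28 after loss of acetonide, dioxolane and silyl ether (C7 ketone, 13,14,15-triol, C3 acid) | CS(=O)(=O)OC[C@@H](C(=C)C/C=C\I)[C@H](CCC(C)=O)/C(C(O)=O)=C/[C@@H](O)[C@@H](O)C(C)(C)O | intermediate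
30 | butenolide (C3 lactone carbonyl, O13 ring oxygen), (4aS,11aR,13R,14R): C4 carries the C4a chain with 3-oxobutyl and, on C11a, CH2OMs and the (4Z)-5-iodopenta-1,4-dien-2-yl group; 14,15-diol free | C=C(C/C=C\I)[C@H](COS(C)(=O)=O)[C@H](CCC(C)=O)C1=C[C@H]([C@@H](O)C(C)(C)O)OC1=O | intermediate
31 | 14-O-triethylsilyl ether of 30 | C=C(C/C=C\I)[C@H](COS(C)(=O)=O)[C@H](CCC(C)=O)C1=C[C@H]([C@@H](O[Si](CC)(CC)CC)C(C)(C)O)OC1=O | intermediate
32 | (Z)-alkenylchromium dichloride from 31 (CrCl2 on C8) | C=C(C/C=C\[Cr](Cl)Cl)[C@H](COS(C)(=O)=O)[C@H](CCC(C)=O)C1=C[C@H]([C@@H](O[Si](CC)(CC)CC)C(C)(C)O)OC1=O | intermediate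
33 | (4aS,7S,11aR,13R,14R)-(8Z)-cyclononenol: nine-membered carbocycle with C7(OH)CH3, C8=C9, C11=CH2; butenolide on C4a, CH2OMs on C11a, 14-OTES | C=C1C/C=C\[C@@](C)(O)CC[C@H](C2=C[C@H]([C@@H](O[Si](CC)(CC)CC)C(C)(C)O)OC2=O)[C@H]1COS(C)(=O)=O | intermediate
34 | (4aS,7S,8R,9R,11aR,13R,14R)-8,9-epoxide of 33, oxirane oxygen syn to the C7 hydroxyl | C=C1C[C@H]2O[C@H]2[C@@](C)(O)CC[C@H](C2=C[C@H]([C@@H](O[Si](CC)(CC)CC)C(C)(C)O)OC2=O)[C@H]1COS(C)(=O)=O | intermediate
35 | lactol of 34 (C3 hemiacetal in the 2,5-dihydrofuran, anomer mixture) | C=C1C[C@H]2O[C@H]2[C@@](C)(O)CC[C@H](C2=C[C@H]([C@@H](O[Si](CC)(CC)CC)C(C)(C)O)OC2O)[C@H]1COS(C)(=O)=O | intermediate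
36 | 14-O-triethylsilyl ether of the target (3S,4aS,7S,8R,9R,11aR,13R,14R) | C=C1C[C@H]2O[C@H]2[C@@](C)(O)CC[C@@H]2C3=C[C@H]([C@@H](O[Si](CC)(CC)CC)C(C)(C)O)O[C@@H]3OC[C@@H]12 | intermediate
37 | CNP0281409.2, (3S,4aS,7S,8R,9R,11aR,13R,14R)-3,13:8,9-diepoxyxenica-4(12),11(19)-diene-7,14,15-triol | C=C1C[C@H]2O[C@H]2[C@@](C)(O)CC[C@@H]2C3=C[C@H]([C@@H](O)C(C)(C)O)O[C@@H]3OC[C@@H]12 | target

## Totals and risks

Total step count: 25. Longest linear sequence: 21 steps (steps 1–3, 6–8, 11–25, from compound 1).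

Steps most likely to fail:

Step 21. The alkenylchromium species may add too slowly to the hindered methyl ketone across a nine-membered transition state, so that protodemetalation or dimerisation take over, or it may attack the wrong carbonyl face. The fallback closes the pyran first, so that the two arms are held gauche on a rigid trans-fused ring before the carbocycle is closed. It sets out from 31: i-Bu2AlH (CH2Cl2, −78 °C) reduces lactone and ketone to the lactol carbinol F1; Cs2CO3 in MeCN closes the pyran by hemiacetal O-alkylation to the bicyclic acetal carbinol F2; Dess–Martin periodinane with NaHCO3 restores the methyl ketone in bicyclic acetal ketone F3; CrCl2/NiCl2 in DMSO then closes the carbocycle on the preorganised scaffold to the tricyclic cyclononenol F4; VO(acac)2/t-BuOOH epoxidation of F4 returns to the route at 36.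

Step 24. Under base the hemiacetal may open to the (Z)-hydroxy enal and isomerise or eliminate faster than it is alkylated. The fallback avoids the alkoxide and activates the electrophile instead. It sets out from 34: NaI in acetone exchanges the mesylate for iodide to give the epoxy butenolide iodide F5; i-Bu2AlH at −78 °C gives the lactol iodide F6; Ag2O in CH2Cl2 promotes silver-assisted alkylation of the neutral hemiacetal, returning to the route at 36.

Step 6. The hindered alumino enoate may add sluggishly to the α,β-dialkoxy aldehyde and with poor facial selectivity. The fallback replaces the aluminium nucleophile by a chromium one. It sets out from 8: Pd(PPh3)4-catalysed syn hydrostannation with Bu3SnH gives the α-stannyl enoate F7; I2 in CH2Cl2 converts it with retention into the α-iodo enoate F8; CrCl2/NiCl2-mediated coupling of F8 with aldehyde 4 (Felkin–Anh addition) returns to the route at 10.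

Further compounds

F1 | step 21 | lactol carbinol: 31 with C3 hemiacetal and C7 secondary alcohol | C=C(C/C=C\I)[C@H](COS(C)(=O)=O)[C@H](CCC(C)O)C1=C[C@H]([C@@H](O[Si](CC)(CC)CC)C(C)(C)O)OC1O
F2 | step 21 | bicyclic acetal carbinol (3S,4aS,11aR,13R,14R) with 3-hydroxybutyl on C4a and (4Z)-5-iodopenta-1,4-dien-2-yl on C11a | CC(O)CC[C@@H]1C2=C[C@H]([C@@H](O[Si](CC)(CC)CC)C(C)(C)O)O[C@@H]2OC[C@H]1C(=C)C/C=C\I
F3 | step 21 | bicyclic acetal ketone: F2 with C7 methyl ketone | CC(=O)CC[C@@H]1C2=C[C@H]([C@@H](O[Si](CC)(CC)CC)C(C)(C)O)O[C@@H]2OC[C@H]1C(=C)C/C=C\I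
F4 | step 21 | tricyclic (8Z)-cyclononenol (3S,4aS,7S,11aR,13R,14R), 14-OTES | C=C1C/C=C\[C@@](C)(O)CC[C@@H]2C3=C[C@H]([C@@H](O[Si](CC)(CC)CC)C(C)(C)O)O[C@@H]3OC[C@@H]12
F5 | step 24 | epoxy butenolide iodide: 34 with C1 iodide in place of the mesylate | C=C1C[C@H]2O[C@H]2[C@@](C)(O)CC[C@H](C2=C[C@H]([C@@H](O[Si](CC)(CC)CC)C(C)(C)O)OC2=O)[C@H]1CI
F6 | step 24 | lactol iodide: F5 with C3 hemiacetal | C=C1C[C@H]2O[C@H]2[C@@](C)(O)CC[C@H](C2=C[C@H]([C@@H](O[Si](CC)(CC)CC)C(C)(C)O)OC2O)[C@H]1CI
F7 | step 6 | methyl (2E)-5-(2-methyl-1,3-dioxolan-2-yl)-2-(tributylstannyl)pent-2-enoate | COC(=O)/C(=C\CCC1(C)OCCO1)[Sn](CCCC)(CCCC)CCCC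
F8 | step 6 | methyl (2E)-2-iodo-5-(2-methyl-1,3-dioxolan-2-yl)pent-2-enoate | COC(=O)/C(I)=C\CCC1(C)OCCO1
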